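**Retrosynthetic overview**
1. Target 9 is cut inside the side chain, between chain carbons C7 and C8 counted from pyrrole C3. The halves are the ω-pyrrolyl acid 5 and tridecanoic acid 6, joined by a reductive Ni-electrocatalytic doubly decarboxylative cross-coupling of their NHPI esters made in the flask. Both carboxyl carbons, of like polarity, leave as CO2.
2. Enabling feature: the substituent on pyrrole C3 is an unbranched, heteroatom-free C19 chain. Its C7 and C8 are plain CH2 groups, six methylenes away from the 1H-pyrrole ring (N1, C2–C5) and the C2 methyl ester. Each half is therefore a primary alkanoic acid, and each radical is an unstabilised primary one that cannot cyclise onto the ring (only 8- or 9-membered closures are open).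
3. Acid 5 comes from primary alcohol 3 by TEMPO/PhI(OAc)2 oxidation.
4. Ring formation: the pyrrole, the only ring, is made first, by silver-catalysed formal [3+2] cycloaddition of dec-9-yn-1-ol 1 with methyl isocyanoacetate 2 (bonds C2–C3 and C4–C5). This places the chain at C3 and the ester at C2 directly.

Key step: step 3

Remark: the target has no stereocentre and no stereogenic double bond, so no stereochemical task arises; all compounds of the main route are achiral.

Step 1
Reactants: 1 dec-9-yn-1-ol; 2 methyl isocyanoacetate
Product: 3 methyl 3-(8-hydroxyoctyl)-1H-pyrrole-2-carboxylate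
Conditions: 1 (1 equiv), 2 (1.5 equiv), Ag2CO3 (10 mol%), NMP, 80 °C
Reagents that add atoms: none
Why: Silver-catalysed isocyanide–alkyne formal [3+2] cycloaddition, in which the silver acetylide of 1 takes up the isocyanide carbon at the terminal alkyne carbon and the α-carbon of the isocyanoacetate then closes onto the internal alkyne carbon, so the chain should end up at C3 next to the ester at C2, with the remote primary hydroxyl as a spectator.

Step 2
Reactants: 3 methyl 3-(8-hydroxyoctyl)-1H-pyrrole-2-carboxylate
Product: 5 methyl 3-(7-carboxyheptyl)-1H-pyrrole-2-carboxylate, via aldehyde 4 (not isolated)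
Conditions: TEMPO (0.2 equiv), PhI(OAc)2 (2.2 equiv), MeCN/H2O 1:1, rt
Reagents that add atoms: water, O
Why: TEMPO/PhI(OAc)2 oxidation in aqueous acetonitrile (alcohol to aldehyde to hydrate to acid through the catalytic oxoammonium salt) should be selective for the unhindered primary alcohol, because the pyrrole is deactivated by its conjugated 2-ester.

Step 3
Reactants: 5 methyl 3-(7-carboxyheptyl)-1H-pyrrole-2-carboxylate; 6 tridecanoic acid
Product: 9 methyl 3-nonadecyl-1H-pyrrole-2-carboxylate, via pyrrolyloctanoate NHPI ester 7 (not isolated), via tridecanoate NHPI ester 8 (not isolated)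
Conditions: 5 (1 equiv), 6 (3 equiv), N-hydroxyphthalimide (4 equiv), DIC (4 equiv), DMAP (10 mol%), DMF, rt; then NiCl2·6H2O (20 mol%), 2,2′:6′,2″-terpyridine (20 mol%), AgNO3 (0.3 equiv), NaI, DMF, (+)Mg/(−)RVC, undivided cell, constant current, rt; aq. HCl work-up
Reagents that add atoms: none
Why: Both acids are converted in the flask into their N-acyloxyphthalimides 7 and 8; cathodically generated low-valent Ni(terpyridine) transfers an electron to each ester, which loses phthalimide anion and CO2 to give an unstabilised primary alkyl radical, and capture of the two alkyl groups at nickel followed by C(sp3)–C(sp3) reductive elimination should form the bond between chain C7 and C8, the sacrificial Mg anode supplying the two electrons. The closest known reaction type is the Ni-electrocatalytic doubly decarboxylative cross-coupling of two primary redox-active esters generated in situ from free acids, the reductive counterpart of a mixed Kolbe electrolysis. No ring is closed and no stereocentre is created. The step needs cross- over homo-coupling, which the threefold excess of the inexpensive acid 6 secures statistically, and both homodimers (tetracosane and the C14-linked bis-pyrrole diester) differ sharply in polarity from 9. It also needs the oxidation-prone 1H-pyrrole to survive, which the cathodic mode secures because the ring never meets the anodic potential of a classical Kolbe coupling, while the methyl ester and the weakly acidic N–H should be inert to the nickel catalyst. The six-methylene spacer keeps the radical centre away from the ring, so neither cyclisation nor stabilisation by the heterocycle can divert it.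

**Compound list**
1 | dec-9-yn-1-ol | OCCCCCCCCC#C | starting material
2 | methyl isocyanoacetate | [C-]#[N+]CC(=O)OC | starting material
3 | methyl 3-(8-hydroxyoctyl)-1H-pyrrole-2-carboxylate | OCCCCCCCCc1cc[nH]c1C(=O)OC | intermediate
4 | methyl 3-(8-oxooctyl)-1H-pyrrole-2-carboxylate | O=CCCCCCCCc1cc[nH]c1C(=O)OC | intermediate (not isolated)
5 | methyl 3-(7-carboxyheptyl)-1H-pyrrole-2-carboxylate, i.e. 8-[2-(methoxycarbonyl)-1H-pyrrol-3-yl]octanoic acid | OC(=O)CCCCCCCc1cc[nH]c1C(=O)OC | intermediate
6 | tridecanoic acid | CCCCCCCCCCCCC(=O)O | starting material
7 | 1,3-dioxoisoindolin-2-yl 8-[2-(methoxycarbonyl)-1H-pyrrol-3-yl]octanoate | COC(=O)c1[nH]ccc1CCCCCCCC(=O)ON1C(=O)c2ccccc2C1=O | intermediate (not isolated)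
8 | 1,3-dioxoisoindolin-2-yl tridecanoate | CCCCCCCCCCCCC(=O)ON1C(=O)c2ccccc2C1=O | intermediate (not isolated)
9 | methyl 3-nonadecyl-1H-pyrrole-2-carboxylate | CCCCCCCCCCCCCCCCCCCc1cc[nH]c1C(=O)OC | target

**Step count**
Total steps: 3. Longest linear sequence: 3 steps (1 to 3 to 5 to 9); tridecanoic acid 6 enters as purchased.

**Steps most likely to fail**

Step 3 (key step). What may go wrong: homo-coupling of each ester and hydrodecarboxylation of the primary radicals may outrun the cross-coupling. Carbodiimide and urea residues from the in-flask activation, or cathodic deprotonation of the pyrrole N–H, may also stall the nickel cycle. The fallback sets out from acid 5 and comes back at target 9. Ester 7 is made separately and isolated (N-hydroxyphthalimide, DIC, cat. DMAP, CH2Cl2, rt). It is then coupled in a nickel-catalysed decarboxylative alkyl–alkyl Negishi-type reaction (NiCl2·glyme 20 mol%, 4,4′-di-tert-butyl-2,2′-bipyridine 40 mol%, THF/DMF, rt) with didodecylzinc F1. F1 is prepared from commercial dodecylmagnesium bromide and ZnCl2 (0.5 equiv) in THF and used in 3 equiv, one of which covers the N–H. This forms the same chain bond by a nucleophile–electrophile pairing that is cross-selective by design.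

Step 1. What may go wrong: silver-mediated self-condensation of the isocyanoacetate, addition of the free hydroxyl to the isocyanide carbon, or slow metalation of the unactivated aliphatic alkyne may consume the partners before cycloaddition. The fallback sets out from methyl isocyanoacetate 2 and comes back at acid 5, building the ring by a Barton–Zard synthesis instead.
- Commercial methyl 9-oxononanoate and nitromethane (cat. tetramethylguanidine, THF, 0 °C) should give, by Henry reaction, methyl 9-hydroxy-10-nitrodecanoate F2 (racemic; the stereocentre is destroyed later).
- Acetylation (Ac2O, cat. H2SO4, 0 °C to rt) should give methyl 9-acetoxy-10-nitrodecanoate F3.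
- With 2 and DBU (2.2 equiv, THF, 0 °C to rt), F3 should eliminate to methyl (E)-10-nitrodec-9-enoate F4 (not isolated), which undergoes the Barton–Zard reaction to methyl 3-(8-methoxy-8-oxooctyl)-1H-pyrrole-2-carboxylate F5.
- LiOH (1.2 equiv, THF/H2O, 0 °C to rt; aq. HCl to pH 3) should saponify only the aliphatic ester and give 5, because the pyrrole-2-carboxylate is a deactivated vinylogous carbamate.

Step 2. What may go wrong: the oxoammonium salt or the iodine(III) reagent may attack the pyrrole ring or its N–H, or the oxidation may stall at the aldehyde stage. The fallback sets out from methyl isocyanoacetate 2 and comes back at acid 5. It carries the carboxyl group at its final oxidation level, so no oxidant meets the pyrrole.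
- Commercial dec-9-ynoic acid is converted into tert-butyl dec-9-ynoate F6 (Boc2O, cat. DMAP, t-BuOH, rt).
- Silver-catalysed cycloaddition with 2 (Ag2CO3 10 mol%, NMP, 80 °C) should give methyl 3-(8-tert-butoxy-8-oxooctyl)-1H-pyrrole-2-carboxylate F7.
- TFA/CH2Cl2 at rt should cleave only the tert-butyl ester and give 5.

**Further compounds**
F1 | step 3 | didodecylzinc | CCCCCCCCCCCC[Zn]CCCCCCCCCCCC
F2 | step 1 | methyl 9-hydroxy-10-nitrodecanoate (racemic) | COC(=O)CCCCCCCC(O)C[N+](=O)[O-]
F3 | step 1 | methyl 9-acetoxy-10-nitrodecanoate (racemic) | COC(=O)CCCCCCCC(OC(C)=O)C[N+](=O)[O-]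
F4 | step 1 | methyl (E)-10-nitrodec-9-enoate | COC(=O)CCCCCCC/C=C/[N+](=O)[O-]
F5 | step 1 | methyl 3-(8-methoxy-8-oxooctyl)-1H-pyrrole-2-carboxylate | COC(=O)CCCCCCCc1cc[nH]c1C(=O)OC
F6 | step 2 | tert-butyl dec-9-ynoate | C#CCCCCCCCC(=O)OC(C)(C)C
F7 | step 2 | methyl 3-(8-tert-butoxy-8-oxooctyl)-1H-pyrrole-2-carboxylate | CC(C)(C)OC(=O)CCCCCCCc1cc[nH]c1C(=O)OC
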